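How much target stands in south-west and in east after 3.0 min, and does it outweigh the isomer of the product?

| flask | substrate | catalyst | remark | time |
|---|---|---|---|---|
| Saturday's | 0.50 mM | 0.87 mol% | run made earlier |  |
| Monday's | 0.50 mM | 0.89 mol% | run made earlier |  |
| south-west | 0.50 mM | 1.2 mol% |  | 3.0 min |
| east | 0.50 mM | 1 mol% |  | 3.0 min |

| run | time / s | target / % |
|---|---|---|
| Saturday's | 10.0 | 9.8 |
| Saturday's | 15.0 | 13.1 |
| Saturday's | 40.0 | 22.8 |
| Saturday's | 90.0 | 27.8 |
| Monday's | 12.0 | 11.1 |
| Monday's | 30.0 | 20.2 |
| Monday's | 60.0 | 25.9 |
| Monday's | 90.0 | 27.9 |

(readings scatter by 0.3 percentage points)

- which of the two there is more of at the end, south-west (target / isomer of the product)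
- which of the two there is more of at the end, east (target / isomer of the product)
- amount of target at the end, in percent of the substrate charged, south-west
- amount of target at the end, in percent of the substrate charged, east

The balance of the catalyst, the smaller charge, gives a clock for any step that passes through it, while a step without it goes by time whatever the loading. If none of the catalyst is lost, a catalysed step advances with substrate charge times loading times time, and this product, counted in units of Saturday's run at its last reading, is the exposure: 2.76 for south-west and 2.30 for east.

Each input can now be weighed. The substrate charge is 0.50 mM throughout, so it cancels. The loadings of the two runs differ by a factor of 1.02, and their last readings, 27.8% and 27.9%, agree within the scatter of 0.3 percentage points. Monday's run gained 2 points for a step of 1.50 in time, and south-west stands ahead of east by a smaller step in exposure, 1.20, so, if target is made through the catalyst, I reckon that loading moves it little on the flattening curve of these readings. What matters is the height of the curve beyond the last readings, where none stands. My own reckoning carries the last readings forward: 27.8% of target in both flasks, with nothing read about the isomer of the product.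

The forecast is slightly higher: 28.6% in south-west (24.5% to 36%) and 28.6% in east (26.5% to 32%), with isomer of the product the larger in both, holding that “conversion is essentially complete”.

South-west gives 25.8% of target and east 26.5%, and target is the larger in both, against 18.5% and 16.0% of isomer of the product. South-west still holds 49% of its substrate at the end. South-west, with the greater exposure at the same time, holds less target than east, a fall of 1.6 points per unit of exposure at that time.

    catalyst + other conformer → catalyst + isomer of the product (k = 2190 M⁻¹ s⁻¹)
    substrate ⇌ other conformer (K = 0.160, k = 0.0159 s⁻¹)
    substrate + catalyst ⇌ catalyst + target (K = 0.510, k = 2730 M⁻¹ s⁻¹)

The neighbour of south-west charged with 1.2 mM of substrate and read at the same time has exposure 6.62, and that fall gives 19.6% of target. The simulation gives 21.0%.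

Readings and results were generated by integration with made-up constants.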